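**Plan**
- Retrosynthesis: the C2 carbonyl is taken back to CH2 and the C4 ester to OH; the C3–C3a bond is then cut (radical closure of an O1-propargyl ether onto a C3a radical from a C3a–C4 epoxide), followed by C3a=C4 (ring-closing metathesis), C6=C7 (Wittig) and C9–C10 (lactone enolate alkylation).
- Forward: the C11a-to-C7 chain is built on a chiral γ-lactone, the enoate arm is added by Wittig olefination, the ten-membered carbocycle is closed by metathesis, and the five-membered O-ring is then stitched on at C3–C3a and oxidized to the lactone.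
- Enabling feature: O1 on C11a is β to C3a, the neighbouring C4 carries oxygen, and C3 bears an exocyclic CH2. A C3a–C4 epoxide next to an O-propargyl group is therefore a latent O1–C2–C3–C3a–C11a ring with the methylidene and the C4–OH already in place.
- Stereochemistry: C11a comes from (R)-5-(hydroxymethyl)oxolan-2-one, C10 from trans alkylation of its enolate, C4 from peripheral epoxidation of the Z-cycloalkene, C3a from ring-controlled trans-fused radical closure, the acyl centre from (S)-2-methylbutanoic anhydride, and the E-enoate from the stabilized ylide.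

Key step: step 13

Remark: ring atoms carry the locants of the target's cyclodeca[b]furan skeleton (O1, C2, C3, C3a, C4–C11, C11a) in all explanations, also for open-chain precursors; compound names use their own systematic numbering. Compounds 1 and 21 are taken as commercial.

**Step 1**
Reactants: 1 (R)-5-(hydroxymethyl)oxolan-2-one
Product: 2 (R)-5-oxooxolane-2-carbaldehyde
Conditions: Dess–Martin periodinane, CH2Cl2, 0 °C to rt
Reagents that add atoms: none
Why: Dess–Martin oxidation of the primary alcohol under near-neutral conditions should give the aldehyde without epimerizing the adjacent C11a centre or opening the lactone.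

**Step 2**
Reactants: 2 (R)-5-oxooxolane-2-carbaldehyde
Product: 3 (R)-5-ethenyloxolan-2-one
Conditions: Ph3PCH3Br, KN(SiMe3)2, THF, −78 °C to 0 °C
Reagents that add atoms: methyltriphenylphosphonium bromide, C[P+](c1ccccc1)(c1ccccc1)c1ccccc1.[Br-]
Why: Wittig methylenation with the lithium-free ylide at low temperature should be faster than enolization of the α-acyloxy aldehyde and than attack on the lactone, so the C11a configuration is kept.

**Step 3**
Reactants: 4 2-(2-bromoethyl)-1,3-dioxolane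
Product: 5 2-(2-iodoethyl)-1,3-dioxolane
Conditions: NaI, acetone, reflux
Reagents that add atoms: sodium iodide, [Na+].[I-]
Why: Finkelstein exchange, driven by precipitation of NaBr, gives the more reactive primary iodide needed for the enolate alkylation.

**Step 4**
Reactants: 3 (R)-5-ethenyloxolan-2-one; 5 2-(2-iodoethyl)-1,3-dioxolane
Product: 7 (3S,5R)-3-[2-(1,3-dioxolan-2-yl)ethyl]-5-ethenyloxolan-2-one, via lithium enolate 6 (not isolated)
Conditions: LiN(iPr)2, THF, −78 °C; then 5, HMPA, −78 to −30 °C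
Reagents that add atoms: none
Why: Alkylation of the lithium enolate of a 5-substituted γ-butyrolactone with a primary iodide takes place anti to the C5 substituent, so the trans-3,5 product should predominate and C10 is set from C11a.

**Step 5**
Reactants: 7 (3S,5R)-3-[2-(1,3-dioxolan-2-yl)ethyl]-5-ethenyloxolan-2-one
Product: 8 (2S,4R)-2-[2-(1,3-dioxolan-2-yl)ethyl]hex-5-ene-1,4-diol
Conditions: LiAlH4, THF, 0 °C
Reagents that add atoms: none
Why: LiAlH4 reduces the lactone to the 1,4-diol and leaves the acetal and the alkene untouched; no stereocentre is affected.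

**Step 6**
Reactants: 8 (2S,4R)-2-[2-(1,3-dioxolan-2-yl)ethyl]hex-5-ene-1,4-diol
Product: 9 (3R,5S)-5-{[tert-butyl(diphenyl)silyl]oxymethyl}-7-(1,3-dioxolan-2-yl)hept-1-en-3-ol
Conditions: TBDPSCl, imidazole, CH2Cl2, 0 °C
Reagents that add atoms: tert-butyl(chloro)diphenylsilane, CC(C)(C)[Si](Cl)(c1ccccc1)c1ccccc1
Why: Silylation with the bulky chlorosilane should be selective for the primary over the secondary allylic hydroxyl.

**Step 7**
Reactants: 9 (3R,5S)-5-{[tert-butyl(diphenyl)silyl]oxymethyl}-7-(1,3-dioxolan-2-yl)hept-1-en-3-ol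
Product: 10 (4S,6R)-4-{[tert-butyl(diphenyl)silyl]oxymethyl}-6-hydroxyoct-7-enal
Conditions: 1 M HCl, THF, rt
Reagents that add atoms: water, O
Why: Acid-catalysed acetal hydrolysis frees the aldehyde; the tert-butyldiphenylsilyl ether and the allylic alcohol should tolerate dilute acid at room temperature.

**Step 8**
Reactants: 11 methyl (triphenylphosphoranylidene)acetate; 12 allyl bromide
Product: 14 methyl 2-(triphenylphosphoranylidene)pent-4-enoate, via phosphonium bromide 13 (not isolated)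
Conditions: CH2Cl2, reflux; then aq. NaOH, rt
Reagents that add atoms: none
Why: C-Alkylation of the stabilized ylide with the allylic bromide gives the phosphonium salt, which NaOH deprotonates to the α-allyl ylide.

**Step 9**
Reactants: 10 (4S,6R)-4-{[tert-butyl(diphenyl)silyl]oxymethyl}-6-hydroxyoct-7-enal; 14 methyl 2-(triphenylphosphoranylidene)pent-4-enoate
Product: 15 methyl (2E,6S,8R)-6-{[tert-butyl(diphenyl)silyl]oxymethyl}-8-hydroxy-2-(prop-2-en-1-yl)deca-2,9-dienoate
Conditions: toluene, 80 °C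
Reagents that add atoms: none
Why: Wittig olefination with the α-substituted stabilized ylide should give the trisubstituted enoate with the ester trans to the chain (E); the free hydroxyl does not interfere.

**Step 10**
Reactants: 15 methyl (2E,6S,8R)-6-{[tert-butyl(diphenyl)silyl]oxymethyl}-8-hydroxy-2-(prop-2-en-1-yl)deca-2,9-dienoate
Product: 16 methyl (1E,5S,7R,8Z)-5-{[tert-butyl(diphenyl)silyl]oxymethyl}-7-hydroxycyclodeca-1,8-diene-1-carboxylate
Conditions: second-generation Grubbs catalyst RuCl2(=CHPh)(PCy3)(H2IMes) (10 mol%), 1,4-benzoquinone (10 mol%), toluene (1 mM), 80 °C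
Reagents that add atoms: none
Why: Ring-closing metathesis joins the two monosubstituted alkenes with loss of ethene; the ring-cis enoate acts as a turn element and is itself inert to the catalyst, and the ten-membered ring should enforce the Z geometry at C3a=C4.

**Step 11**
Reactants: 16 methyl (1E,5S,7R,8Z)-5-{[tert-butyl(diphenyl)silyl]oxymethyl}-7-hydroxycyclodeca-1,8-diene-1-carboxylate; 17 propargyl bromide
Product: 18 methyl (1E,5S,7R,8Z)-5-{[tert-butyl(diphenyl)silyl]oxymethyl}-7-(prop-2-yn-1-yloxy)cyclodeca-1,8-diene-1-carboxylate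
Conditions: NaH, Bu4NI (cat.), THF, 0 °C to rt
Reagents that add atoms: none
Why: Williamson etherification of the secondary allylic alkoxide with the reactive propargylic bromide installs the radical acceptor; at 0 °C intermolecular alkylation should outrun transannular addition of the alkoxide to the trisubstituted enoate.

**Step 12**
Reactants: 18 methyl (1E,5S,7R,8Z)-5-{[tert-butyl(diphenyl)silyl]oxymethyl}-7-(prop-2-yn-1-yloxy)cyclodeca-1,8-diene-1-carboxylate
Product: 19 methyl (1E,5S,7R,8R,9R)-5-{[tert-butyl(diphenyl)silyl]oxymethyl}-8,9-epoxy-7-(prop-2-yn-1-yloxy)cyclodec-1-ene-1-carboxylate (cis-epoxide, oxygen on the ring face opposite to the propargyloxy group)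
Conditions: m-CPBA, CH2Cl2, 0 °C
Reagents that add atoms: 3-chloroperoxybenzoic acid, OOC(=O)c1cccc(Cl)c1
Why: Prilezhaev epoxidation touches only the electron-rich Z-disubstituted alkene (enoate and alkyne are inert); allylic 1,3-strain holds the C11a–H in the alkene plane and the ring chain covers one face, so the peracid should attack the peripheral face that carries the propargyloxy group and set C4 with the configuration of the target.

**Step 13**
Reactants: 19 methyl (1E,5S,7R,8R,9R)-5-{[tert-butyl(diphenyl)silyl]oxymethyl}-8,9-epoxy-7-(prop-2-yn-1-yloxy)cyclodec-1-ene-1-carboxylate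
Product: 20 methyl (3aR,4R,6E,10S,11aR)-10-{[tert-butyl(diphenyl)silyl]oxymethyl}-4-hydroxy-3-methylidene-2,3,3a,4,5,8,9,10,11,11a-decahydrocyclodeca[b]furan-6-carboxylate
Conditions: Cp2TiCl2 (20 mol%), Mn dust, 2,4,6-collidine hydrochloride, THF, rt, slow addition of 19
Reagents that add atoms: none
Why: Cp2TiCl (trivalent titanium, regenerated by Mn and the collidinium salt) transfers one electron to the epoxide and cleaves the C3a–O bond; the β-titanoxy C3a radical adds to the alkyne of the propargyl ether, the vinyl radical is reduced and protonated to the exocyclic methylene, and the Ti–O bond at C4 is protonolysed. The closest known reaction type is the Nugent–RajanBabu titanocene epoxide opening with radical cyclization, as applied to acyclic 2,3-epoxy propargyl ethers to give 3-methylidene tetrahydrofurans. The ring O1–C2–C3–C3a–C11a closes in the 5-exo-dig mode. C3a is the only new stereocentre and is set by the macrocycle: with the C11a–H eclipsing the C3a–C4 bond, the propargyloxy arm lies over the peripheral lobe of the planar radical and bonds on the face the epoxide oxygen has left, which should give the trans ring fusion (H3a and H11a anti) with C3 cis to the C4 oxygen, whose configuration is carried over unchanged from the epoxide. The step needs homolysis of C3a–O and not C4–O, for which the β-alkoxy substituent on C11a is relied on, as in 2,3-epoxy ethers. It also needs cyclization to be faster than capture of the radical by a second titanium (kept low by the catalytic protocol) and faster than transannular attack on the enoate, which would be a disfavoured 5-endo closure at C7.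

**Step 14**
Reactants: 20 methyl (3aR,4R,6E,10S,11aR)-10-{[tert-butyl(diphenyl)silyl]oxymethyl}-4-hydroxy-3-methylidene-2,3,3a,4,5,8,9,10,11,11a-decahydrocyclodeca[b]furan-6-carboxylate; 21 (S)-2-methylbutanoic anhydride
Product: 22 methyl (3aS,4R,6E,10S,11aR)-10-{[tert-butyl(diphenyl)silyl]oxymethyl}-3-methylidene-4-{[(2S)-2-methylbutanoyl]oxy}-2,3,3a,4,5,8,9,10,11,11a-decahydrocyclodeca[b]furan-6-carboxylate
Conditions: 4-(dimethylamino)pyridine (cat.), Et3N, CH2Cl2, rt
Reagents that add atoms: none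
Why: Acylation of the secondary alcohol with the anhydride under nucleophilic catalysis (Steglich-type acyl transfer) should proceed without touching the α-stereocentre of the acyl group; the change of the C3a descriptor is only a change of CIP priorities.

**Step 15**
Reactants: 22 methyl (3aS,4R,6E,10S,11aR)-10-{[tert-butyl(diphenyl)silyl]oxymethyl}-3-methylidene-4-{[(2S)-2-methylbutanoyl]oxy}-2,3,3a,4,5,8,9,10,11,11a-decahydrocyclodeca[b]furan-6-carboxylate
Product: 23 methyl (3aS,4R,6E,10S,11aR)-10-{[tert-butyl(diphenyl)silyl]oxymethyl}-3-methylidene-4-{[(2S)-2-methylbutanoyl]oxy}-2-oxo-2,3,3a,4,5,8,9,10,11,11a-decahydrocyclodeca[b]furan-6-carboxylate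
Conditions: CrO3, pyridine, CH2Cl2, rt
Reagents that add atoms: chromium trioxide, O=[Cr](=O)=O
Why: Allylic oxidation with CrO3–pyridine (Collins reagent) should attack C2, the only methylene that is both allylic and α to the ring oxygen, and convert the 3-methylidene tetrahydrofuran into the α-methylene-γ-butyrolactone.

**Step 16**
Reactants: 23 methyl (3aS,4R,6E,10S,11aR)-10-{[tert-butyl(diphenyl)silyl]oxymethyl}-3-methylidene-4-{[(2S)-2-methylbutanoyl]oxy}-2-oxo-2,3,3a,4,5,8,9,10,11,11a-decahydrocyclodeca[b]furan-6-carboxylate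
Product: 24 methyl (3aS,4R,6E,10S,11aR)-10-(hydroxymethyl)-3-methylidene-4-{[(2S)-2-methylbutanoyl]oxy}-2-oxo-2,3,3a,4,5,8,9,10,11,11a-decahydrocyclodeca[b]furan-6-carboxylate
Conditions: HF·pyridine, pyridine, THF, 0 °C to rt
Reagents that add atoms: none
Why: Fluoride cleavage of the silyl ether with pyridine-buffered HF should free the primary alcohol without adding to the methylene lactone or cleaving the esters.

**Compound list**
1 | (R)-5-(hydroxymethyl)oxolan-2-one | O=C1CC[C@H](CO)O1 | starting material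
2 | (R)-5-oxooxolane-2-carbaldehyde | O=C1CC[C@H](C=O)O1 | intermediate
3 | (R)-5-ethenyloxolan-2-one | O=C1CC[C@H](C=C)O1 | intermediate
4 | 2-(2-bromoethyl)-1,3-dioxolane | BrCCC1OCCO1 | starting material
5 | 2-(2-iodoethyl)-1,3-dioxolane | ICCC1OCCO1 | intermediate
6 | lithium (R)-5-ethenyl-4,5-dihydrofuran-2-olate (lithium enolate of 3) | [Li]OC1=CC[C@H](C=C)O1 | intermediate (not isolated)
7 | (3S,5R)-3-[2-(1,3-dioxolan-2-yl)ethyl]-5-ethenyloxolan-2-one | O=C1[C@@H](CCC2OCCO2)C[C@H](C=C)O1 | intermediate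
8 | (2S,4R)-2-[2-(1,3-dioxolan-2-yl)ethyl]hex-5-ene-1,4-diol | OC[C@@H](CCC1OCCO1)C[C@@H](O)C=C | intermediate
9 | (3R,5S)-5-{[tert-butyl(diphenyl)silyl]oxymethyl}-7-(1,3-dioxolan-2-yl)hept-1-en-3-ol | CC(C)(C)[Si](OC[C@@H](CCC1OCCO1)C[C@@H](O)C=C)(c1ccccc1)c1ccccc1 | intermediate
10 | (4S,6R)-4-{[tert-butyl(diphenyl)silyl]oxymethyl}-6-hydroxyoct-7-enal | CC(C)(C)[Si](OC[C@@H](CCC=O)C[C@@H](O)C=C)(c1ccccc1)c1ccccc1 | intermediate
11 | methyl (triphenylphosphoranylidene)acetate | COC(=O)C=P(c1ccccc1)(c1ccccc1)c1ccccc1 | starting material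
12 | allyl bromide (3-bromoprop-1-ene) | C=CCBr | starting material
13 | (1-methoxy-1-oxopent-4-en-2-yl)triphenylphosphonium bromide | COC(=O)C(CC=C)[P+](c1ccccc1)(c1ccccc1)c1ccccc1.[Br-] | intermediate (not isolated)
14 | methyl 2-(triphenylphosphoranylidene)pent-4-enoate | COC(=O)C(CC=C)=P(c1ccccc1)(c1ccccc1)c1ccccc1 | intermediate
15 | methyl (2E,6S,8R)-6-{[tert-butyl(diphenyl)silyl]oxymethyl}-8-hydroxy-2-(prop-2-en-1-yl)deca-2,9-dienoate | C=C[C@H](O)C[C@@H](CO[Si](c1ccccc1)(c1ccccc1)C(C)(C)C)CC/C=C(/C(=O)OC)CC=C | intermediate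
16 | methyl (1E,5S,7R,8Z)-5-{[tert-butyl(diphenyl)silyl]oxymethyl}-7-hydroxycyclodeca-1,8-diene-1-carboxylate | C1[C@@H](O)/C=C\C/C(C(=O)OC)=C\CC[C@@H]1CO[Si](c2ccccc2)(c2ccccc2)C(C)(C)C | intermediate
17 | propargyl bromide (3-bromoprop-1-yne) | C#CCBr | starting material
18 | methyl (1E,5S,7R,8Z)-5-{[tert-butyl(diphenyl)silyl]oxymethyl}-7-(prop-2-yn-1-yloxy)cyclodeca-1,8-diene-1-carboxylate | C1[C@@H](OCC#C)/C=C\C/C(C(=O)OC)=C\CC[C@@H]1CO[Si](c2ccccc2)(c2ccccc2)C(C)(C)C | intermediate
19 | methyl (1E,5S,7R,8R,9R)-5-{[tert-butyl(diphenyl)silyl]oxymethyl}-8,9-epoxy-7-(prop-2-yn-1-yloxy)cyclodec-1-ene-1-carboxylate | C1[C@@H](OCC#C)[C@@H]2O[C@@H]2C/C(C(=O)OC)=C\CC[C@@H]1CO[Si](c3ccccc3)(c3ccccc3)C(C)(C)C | intermediate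
20 | methyl (3aR,4R,6E,10S,11aR)-10-{[tert-butyl(diphenyl)silyl]oxymethyl}-4-hydroxy-3-methylidene-2,3,3a,4,5,8,9,10,11,11a-decahydrocyclodeca[b]furan-6-carboxylate | C=C1CO[C@@H]2C[C@@H](CO[Si](c3ccccc3)(c3ccccc3)C(C)(C)C)CC/C=C(/C(=O)OC)C[C@@H](O)[C@@H]12 | intermediate
21 | (S)-2-methylbutanoic anhydride | CC[C@H](C)C(=O)OC(=O)[C@@H](C)CC | starting material
22 | methyl (3aS,4R,6E,10S,11aR)-10-{[tert-butyl(diphenyl)silyl]oxymethyl}-3-methylidene-4-{[(2S)-2-methylbutanoyl]oxy}-2,3,3a,4,5,8,9,10,11,11a-decahydrocyclodeca[b]furan-6-carboxylate | C=C1CO[C@@H]2C[C@@H](CO[Si](c3ccccc3)(c3ccccc3)C(C)(C)C)CC/C=C(/C(=O)OC)C[C@@H](OC(=O)[C@@H](C)CC)[C@@H]12 | intermediate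
23 | methyl (3aS,4R,6E,10S,11aR)-10-{[tert-butyl(diphenyl)silyl]oxymethyl}-3-methylidene-4-{[(2S)-2-methylbutanoyl]oxy}-2-oxo-2,3,3a,4,5,8,9,10,11,11a-decahydrocyclodeca[b]furan-6-carboxylate | C=C1C(=O)O[C@@H]2C[C@@H](CO[Si](c3ccccc3)(c3ccccc3)C(C)(C)C)CC/C=C(/C(=O)OC)C[C@@H](OC(=O)[C@@H](C)CC)[C@@H]12 | intermediate
24 | methyl (3aS,4R,6E,10S,11aR)-10-(hydroxymethyl)-3-methylidene-4-{[(2S)-2-methylbutanoyl]oxy}-2-oxo-2,3,3a,4,5,8,9,10,11,11a-decahydrocyclodeca[b]furan-6-carboxylate | C=C1C(=O)O[C@@H]2C[C@@H](CO)CC/C=C(/C(=O)OC)C[C@@H](OC(=O)[C@@H](C)CC)[C@@H]12 | target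

**Step count**
Total: 16 steps. Longest linear sequence: 14 steps (from 1 through steps 1, 2, 4–7 and 9–16).

**Steps most likely to fail**

Step 13. The epoxide may be opened at the C4–O bond instead of the C3a–O bond, or the C3a radical may be captured by a second trivalent titanium and lose the C4 oxygen by β-elimination before it reaches the alkyne. The fallback sets out from 18 and comes back at 22; it generates the C3a radical from a defined C–O bond with tin hydride. Dihydroxylation of the C3a=C4 bond from the peripheral face (OsO4 cat., N-methylmorpholine N-oxide, acetone/H2O) should give the diol methyl (1E,5S,7R,8R,9R)-5-{[tert-butyl(diphenyl)silyl]oxymethyl}-8,9-dihydroxy-7-(prop-2-yn-1-yloxy)cyclodec-1-ene-1-carboxylate F1. Acylation of the less hindered C4 hydroxyl with 21 (4-(dimethylamino)pyridine, CH2Cl2, −40 °C) should give the monoester methyl (1E,5S,7R,8S,9R)-5-{[tert-butyl(diphenyl)silyl]oxymethyl}-8-hydroxy-9-{[(2S)-2-methylbutanoyl]oxy}-7-(prop-2-yn-1-yloxy)cyclodec-1-ene-1-carboxylate F2. 1,1'-Thiocarbonyldiimidazole (1,2-dichloroethane, 60 °C) then gives the C3a thiocarbonyl derivative methyl (1E,5S,7R,8S,9R)-5-{[tert-butyl(diphenyl)silyl]oxymethyl}-8-[(1H-imidazol-1-ylcarbonothioyl)oxy]-9-{[(2S)-2-methylbutanoyl]oxy}-7-(prop-2-yn-1-yloxy)cyclodec-1-ene-1-carboxylate F3. Barton–McCombie radical generation (Bu3SnH, AIBN, benzene, 80 °C, slow addition) with 5-exo-dig closure and hydrogen transfer to the vinyl radical leads to 22.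

Step 10. Intermolecular metathesis (oligomerization) may outrun closure of the strained ten-membered diene, or the skipped diene may isomerize. The fallback sets out from 10 (with 11) and comes back at 16; it closes the ring at C3a–C11a by a Nozaki–Hiyama–Kishi reaction.
- Ethyl (Z)-3-iodoacrylate is reduced (iBu2AlH, CH2Cl2, −78 °C) to (Z)-3-iodoprop-2-en-1-ol F4 and converted (CBr4, PPh3, Appel reaction) into (Z)-3-bromo-1-iodoprop-1-ene F5.
- Alkylation of 11 with F5 as in step 8 gives [(4Z)-5-iodo-1-methoxy-1-oxopent-4-en-2-yl]triphenylphosphonium bromide F6 and, with aq. NaOH, methyl (4Z)-5-iodo-2-(triphenylphosphoranylidene)pent-4-enoate F7.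
- Wittig reaction of F7 with 10 should give methyl (2E,6S,8R)-6-{[tert-butyl(diphenyl)silyl]oxymethyl}-8-hydroxy-2-[(2Z)-3-iodoprop-2-en-1-yl]deca-2,9-dienoate F8.
- Lemieux–Johnson cleavage of the vinyl carbinol (OsO4 cat., NaIO4, 2,6-lutidine, dioxane/H2O) gives methyl (2E,6S)-6-{[tert-butyl(diphenyl)silyl]oxymethyl}-2-[(2Z)-3-iodoprop-2-en-1-yl]-8-oxooct-2-enoate F9.
- CrCl2 (divalent chromium) with NiCl2 (cat.) in DMSO/THF at high dilution closes the ring with retention of the Z geometry to give 16 together with its carbinol epimer methyl (1E,5S,7S,8Z)-5-{[tert-butyl(diphenyl)silyl]oxymethyl}-7-hydroxycyclodeca-1,8-diene-1-carboxylate F10.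
- The mixture is converged by MnO2 oxidation to methyl (1E,5S,8Z)-5-{[tert-butyl(diphenyl)silyl]oxymethyl}-7-oxocyclodeca-1,8-diene-1-carboxylate F11 and Corey–Bakshi–Shibata reduction (BH3·SMe2, (S)-1-methyl-3,3-diphenyltetrahydro-1H,3H-pyrrolo[1,2-c][1,3,2]oxazaborole) to 16.

Step 12. The peracid may be delivered to the other face of the C3a=C4 bond, which would give the wrong C4 configuration. The fallback sets out from 18 and comes back at 19; it inverts the facial outcome in two steps. N-Bromosuccinimide in aqueous 1,2-dimethoxyethane places bromine on the accessible face and water anti at C4, which should give methyl (1E,5S,7R,8S,9R)-8-bromo-5-{[tert-butyl(diphenyl)silyl]oxymethyl}-9-hydroxy-7-(prop-2-yn-1-yloxy)cyclodec-1-ene-1-carboxylate F12. K2CO3 in MeOH then closes the epoxide on the opposite face to give 19; the regioisomeric bromohydrin would give the same epoxide.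

**Further compounds**
F1 | step 13 | methyl (1E,5S,7R,8R,9R)-5-{[tert-butyl(diphenyl)silyl]oxymethyl}-8,9-dihydroxy-7-(prop-2-yn-1-yloxy)cyclodec-1-ene-1-carboxylate | C1[C@@H](OCC#C)[C@H](O)[C@H](O)C/C(C(=O)OC)=C\CC[C@@H]1CO[Si](c2ccccc2)(c2ccccc2)C(C)(C)C
F2 | step 13 | methyl (1E,5S,7R,8S,9R)-5-{[tert-butyl(diphenyl)silyl]oxymethyl}-8-hydroxy-9-{[(2S)-2-methylbutanoyl]oxy}-7-(prop-2-yn-1-yloxy)cyclodec-1-ene-1-carboxylate | C1[C@@H](OCC#C)[C@H](O)[C@H](OC(=O)[C@@H](C)CC)C/C(C(=O)OC)=C\CC[C@@H]1CO[Si](c2ccccc2)(c2ccccc2)C(C)(C)C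
F3 | step 13 | methyl (1E,5S,7R,8S,9R)-5-{[tert-butyl(diphenyl)silyl]oxymethyl}-8-[(1H-imidazol-1-ylcarbonothioyl)oxy]-9-{[(2S)-2-methylbutanoyl]oxy}-7-(prop-2-yn-1-yloxy)cyclodec-1-ene-1-carboxylate | C1[C@@H](OCC#C)[C@H](OC(=S)n2ccnc2)[C@H](OC(=O)[C@@H](C)CC)C/C(C(=O)OC)=C\CC[C@@H]1CO[Si](c2ccccc2)(c2ccccc2)C(C)(C)C
F4 | step 10 | (Z)-3-iodoprop-2-en-1-ol | OC/C=C\I
F5 | step 10 | (Z)-3-bromo-1-iodoprop-1-ene | BrC/C=C\I
F6 | step 10 | [(4Z)-5-iodo-1-methoxy-1-oxopent-4-en-2-yl]triphenylphosphonium bromide | COC(=O)C(C/C=C\I)[P+](c1ccccc1)(c1ccccc1)c1ccccc1.[Br-]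
F7 | step 10 | methyl (4Z)-5-iodo-2-(triphenylphosphoranylidene)pent-4-enoate | COC(=O)C(C/C=C\I)=P(c1ccccc1)(c1ccccc1)c1ccccc1
F8 | step 10 | methyl (2E,6S,8R)-6-{[tert-butyl(diphenyl)silyl]oxymethyl}-8-hydroxy-2-[(2Z)-3-iodoprop-2-en-1-yl]deca-2,9-dienoate | C=C[C@H](O)C[C@@H](CO[Si](c1ccccc1)(c1ccccc1)C(C)(C)C)CC/C=C(/C(=O)OC)C/C=C\I
F9 | step 10 | methyl (2E,6S)-6-{[tert-butyl(diphenyl)silyl]oxymethyl}-2-[(2Z)-3-iodoprop-2-en-1-yl]-8-oxooct-2-enoate | O=CC[C@@H](CO[Si](c1ccccc1)(c1ccccc1)C(C)(C)C)CC/C=C(/C(=O)OC)C/C=C\I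
F10 | step 10 | methyl (1E,5S,7S,8Z)-5-{[tert-butyl(diphenyl)silyl]oxymethyl}-7-hydroxycyclodeca-1,8-diene-1-carboxylate | C1[C@H](O)/C=C\C/C(C(=O)OC)=C\CC[C@@H]1CO[Si](c2ccccc2)(c2ccccc2)C(C)(C)C
F11 | step 10 | methyl (1E,5S,8Z)-5-{[tert-butyl(diphenyl)silyl]oxymethyl}-7-oxocyclodeca-1,8-diene-1-carboxylate | C1C(=O)/C=C\C/C(C(=O)OC)=C\CC[C@@H]1CO[Si](c2ccccc2)(c2ccccc2)C(C)(C)C
F12 | step 12 | methyl (1E,5S,7R,8S,9R)-8-bromo-5-{[tert-butyl(diphenyl)silyl]oxymethyl}-9-hydroxy-7-(prop-2-yn-1-yloxy)cyclodec-1-ene-1-carboxylate | C1[C@@H](OCC#C)[C@@H](Br)[C@H](O)C/C(C(=O)OC)=C\CC[C@@H]1CO[Si](c2ccccc2)(c2ccccc2)C(C)(C)C
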